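The pyran ring is opened at C4–C4a. C4 is carried as the α-carbon of a carboxylic acid: the carboxyl group first activates an (E)-4-aryloxycrotonate for a rhodium-catalysed asymmetric arylation that sets C3 (S), then leaves as CO2. In the key step the precursor, the open-chain N-hydroxyphthalimide ester of an (S)-3-aryl-4-aryloxybutanoic acid, gives the primary C4 radical under photoredox catalysis, and this closes the six-membered ring on the unfunctionalised C4a–H of the A ring, uniting two carbons that are both donors in polar chemistry. The step exploits C4a as the unhindered A-ring carbon ortho to O1 and para to the 7-methoxy group, at the end of the chain C4–C3–C2–O1–C8a–C4a. The B-ring quinone is unmasked last.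

Key step: step 7

Assumption: the SMILES is read as (3S). Isoflavan numbering is used throughout (O1, C2, C3, C4, C4a–C8a for the chroman, primed numbers for the B ring). Compounds 1, 6 and 7 are taken as commercial.

Step 1
Reactants: 1 2,3-dimethoxyphenol
Product: 2 1,2-dimethoxy-3-(methoxymethoxy)benzene
Conditions: MOMCl, K2CO3, acetone, 0 °C to rt
Reagents that add atoms: chloromethyl methyl ether (MOMCl), COCCl
Why: Williamson-type O-alkylation of the phenoxide with the reactive α-chloro ether masks the future quinone oxygen and installs the group that directs the next lithiation.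

Step 2
Reactants: 2 1,2-dimethoxy-3-(methoxymethoxy)benzene
Product: 5 [3,4-dimethoxy-2-(methoxymethoxy)phenyl]boronic acid, via aryllithium 3 (not isolated), via lithium aryltriisopropoxyborate 4 (not isolated)
Conditions: n-BuLi, THF, 0 °C to rt; B(OiPr)3, −78 °C to rt; then 1 M HCl to pH 6, 0 °C
Reagents that add atoms: triisopropyl borate, CC(C)OB(OC(C)C)OC(C)C; water, O
Why: Directed ortho-metalation, in which the chelating OMOM group outcompetes the methoxy groups so that lithiation should occur at its only free ortho carbon, followed by electrophilic borylation and a hydrolysis mild enough to keep the acetal.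

Step 3
Reactants: 6 3,4-dimethoxyphenol; 7 methyl (E)-4-bromobut-2-enoate
Product: 8 methyl (E)-4-(3,4-dimethoxyphenoxy)but-2-enoate
Conditions: K2CO3, acetone, reflux
Reagents that add atoms: none
Why: Williamson ether synthesis (SN2) at the primary allylic bromide, with a base too weak to disturb the (E)-enoate.

Step 4
Reactants: 8 methyl (E)-4-(3,4-dimethoxyphenoxy)but-2-enoate; 5 [3,4-dimethoxy-2-(methoxymethoxy)phenyl]boronic acid
Product: 9 methyl (3S)-3-[3,4-dimethoxy-2-(methoxymethoxy)phenyl]-4-(3,4-dimethoxyphenoxy)butanoate
Conditions: [Rh(OH)((R)-binap)]2 (1.5 mol %), 5 (2 equiv), dioxane/H2O 10:1, 40 °C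
Reagents that add atoms: none
Why: Hayashi–Miyaura asymmetric 1,4-addition, in which the aryl–rhodium/(R)-BINAP species should insert the (E)-enoate through its α-re face, as the accepted quadrant model for (E)-enoates predicts, which sets C3 as (S) before water protonates the oxa-π-allyl rhodium (the antipodal ligand is at hand should the sense prove opposite).

Step 5
Reactants: 9 methyl (3S)-3-[3,4-dimethoxy-2-(methoxymethoxy)phenyl]-4-(3,4-dimethoxyphenoxy)butanoate
Product: 11 (3S)-3-[3,4-dimethoxy-2-(methoxymethoxy)phenyl]-4-(3,4-dimethoxyphenoxy)butanoic acid, via lithium carboxylate 10 (not isolated)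
Conditions: LiOH, THF/MeOH/H2O, rt; then 1 M HCl to pH 4, 0 °C
Reagents that add atoms: lithium hydroxide, [Li+].[OH-]
Why: Saponification (BAc2) of the methyl ester, safe for C3 because the stereocentre is β to the carbonyl and the aryloxide sits γ and cannot leave by E1cB, while the brief cold acidification spares the MOM acetal.

Step 6
Reactants: 11 (3S)-3-[3,4-dimethoxy-2-(methoxymethoxy)phenyl]-4-(3,4-dimethoxyphenoxy)butanoic acid
Product: 12 1,3-dioxoisoindolin-2-yl (3S)-3-[3,4-dimethoxy-2-(methoxymethoxy)phenyl]-4-(3,4-dimethoxyphenoxy)butanoate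
Conditions: N-hydroxyphthalimide, DIC, DMAP (10 mol %), CH2Cl2, rt
Reagents that add atoms: N-hydroxyphthalimide, O=C1c2ccccc2C(=O)N1O
Why: Steglich-type carbodiimide esterification gives the redox-active ester under neutral conditions that touch neither the acetal nor C3.

Step 7
Reactants: 12 1,3-dioxoisoindolin-2-yl (3S)-3-[3,4-dimethoxy-2-(methoxymethoxy)phenyl]-4-(3,4-dimethoxyphenoxy)butanoate
Product: 14 (3S)-3-[3,4-dimethoxy-2-(methoxymethoxy)phenyl]-6,7-dimethoxy-3,4-dihydro-2H-chromene, via primary C4 radical 13 (not isolated)
Conditions: 4CzIPN (5 mol %), DMSO (0.02 M), 450 nm LEDs, N2, rt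
Reagents that add atoms: none
Why: Single-electron reduction of the N-(acyloxy)phthalimide within the photocatalytic cycle (the trialkoxy A ring can act as reductive quencher of excited 4CzIPN) cleaves the N–O bond and expels CO2, so that the former α-carbon becomes the primary C4 radical 13. This radical adds to the free A-ring carbon ortho to O1 and para to the 7-methoxy group (the future C4a), and the cyclohexadienyl radical is oxidised in the catalytic cycle and deprotonated by the phthalimide anion, which makes the step redox-neutral. The reaction type is the known photoredox decarboxylative intramolecular arene alkylation of redox-active esters (homolytic aromatic substitution), which joins a carboxylic acid α-carbon and an electron-rich arene carbon that polar chemistry could not unite. The pyran ring closes in the six-membered ortho mode (Ar2-6, formally 6-exo-trig on the C4a=C5 bond), whereas five-membered ipso attack at C8a is reversible and unproductive because it would have to expel an alkoxyl radical. No stereocentre is formed, and C3 stays (S) because the radical sits on the neighbouring carbon and no bond at C3 is broken. The step needs attack at C4a rather than at the other ortho carbon (C8 of the target) and ring closure faster than hydrogen abstraction or 1,2-aryl shift: C8 is flanked by O1 and the 7-methoxy group while C4a has a free neighbour, and high dilution in a poor hydrogen-donor medium favours cyclisation.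

Step 8
Reactants: 14 (3S)-3-[3,4-dimethoxy-2-(methoxymethoxy)phenyl]-6,7-dimethoxy-3,4-dihydro-2H-chromene
Product: 15 6-[(3S)-6,7-dimethoxy-3,4-dihydro-2H-chromen-3-yl]-2,3-dimethoxyphenol
Conditions: conc. HCl (cat.), MeOH, 50 °C
Reagents that add atoms: none
Why: Acid-catalysed transacetalisation passes the methoxymethyl group to methanol and frees the 2'-phenol, while the aryl methyl ethers, the chroman ether and C3 are inert to these conditions.

Step 9
Reactants: 15 6-[(3S)-6,7-dimethoxy-3,4-dihydro-2H-chromen-3-yl]-2,3-dimethoxyphenol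
Product: 16 5-[(3S)-6,7-dimethoxy-3,4-dihydro-2H-chromen-3-yl]-2,3-dimethoxycyclohexa-2,5-diene-1,4-dione
Conditions: (KSO3)2NO (2.5 equiv), KH2PO4 buffer, acetone/H2O, rt
Reagents that add atoms: potassium nitrosodisulfonate (Fremy's salt), [K+].[K+].[O]N(S(=O)(=O)[O-])S(=O)(=O)[O-]
Why: Teuber oxidation, in which one equivalent of the nitroxyl abstracts the phenolic hydrogen and a second delivers oxygen to the free para carbon C5', so that only the B ring (the sole free phenol) is oxidised and the near-neutral buffer avoids tautomerisation at C3.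

Compound list
1 | 2,3-dimethoxyphenol | COc1cccc(O)c1OC | starting material
2 | 1,2-dimethoxy-3-(methoxymethoxy)benzene | COCOc1cccc(OC)c1OC | intermediate
3 | [3,4-dimethoxy-2-(methoxymethoxy)phenyl]lithium (not isolated) | [Li]c1ccc(OC)c(OC)c1OCOC | intermediate
4 | lithium [3,4-dimethoxy-2-(methoxymethoxy)phenyl]triisopropoxyborate (not isolated) | [Li+].COCOc1c(ccc(OC)c1OC)[B-](OC(C)C)(OC(C)C)OC(C)C | intermediate
5 | [3,4-dimethoxy-2-(methoxymethoxy)phenyl]boronic acid | COCOc1c(ccc(OC)c1OC)B(O)O | intermediate
6 | 3,4-dimethoxyphenol | COc1ccc(O)cc1OC | starting material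
7 | methyl (E)-4-bromobut-2-enoate | COC(=O)/C=C/CBr | starting material
8 | methyl (E)-4-(3,4-dimethoxyphenoxy)but-2-enoate | COC(=O)/C=C/COc1ccc(OC)c(OC)c1 | intermediate
9 | methyl (3S)-3-[3,4-dimethoxy-2-(methoxymethoxy)phenyl]-4-(3,4-dimethoxyphenoxy)butanoate | COCOc1c(ccc(OC)c1OC)[C@@H](COc2ccc(OC)c(OC)c2)CC(=O)OC | intermediate
10 | lithium (3S)-3-[3,4-dimethoxy-2-(methoxymethoxy)phenyl]-4-(3,4-dimethoxyphenoxy)butanoate (not isolated) | [Li+].COCOc1c(ccc(OC)c1OC)[C@@H](COc2ccc(OC)c(OC)c2)CC(=O)[O-] | intermediate
11 | (3S)-3-[3,4-dimethoxy-2-(methoxymethoxy)phenyl]-4-(3,4-dimethoxyphenoxy)butanoic acid | COCOc1c(ccc(OC)c1OC)[C@@H](COc2ccc(OC)c(OC)c2)CC(=O)O | intermediate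
12 | 1,3-dioxoisoindolin-2-yl (3S)-3-[3,4-dimethoxy-2-(methoxymethoxy)phenyl]-4-(3,4-dimethoxyphenoxy)butanoate | COCOc1c(ccc(OC)c1OC)[C@@H](COc2ccc(OC)c(OC)c2)CC(=O)ON3C(=O)c4ccccc4C3=O | intermediate
13 | (2S)-2-[3,4-dimethoxy-2-(methoxymethoxy)phenyl]-3-(3,4-dimethoxyphenoxy)propyl radical (not isolated) | COCOc1c(ccc(OC)c1OC)[C@@H](COc2ccc(OC)c(OC)c2)[CH2] | intermediate
14 | (3S)-3-[3,4-dimethoxy-2-(methoxymethoxy)phenyl]-6,7-dimethoxy-3,4-dihydro-2H-chromene | COCOc1c(ccc(OC)c1OC)[C@H]2COc3cc(OC)c(OC)cc3C2 | intermediate
15 | 6-[(3S)-6,7-dimethoxy-3,4-dihydro-2H-chromen-3-yl]-2,3-dimethoxyphenol | Oc1c(ccc(OC)c1OC)[C@H]2COc3cc(OC)c(OC)cc3C2 | intermediate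
16 | 5-[(3S)-6,7-dimethoxy-3,4-dihydro-2H-chromen-3-yl]-2,3-dimethoxycyclohexa-2,5-diene-1,4-dione | COC1=C(OC)C(=O)C([C@H]2COc3cc(OC)c(OC)cc3C2)=CC1=O | target

Total steps: 9. Longest linear sequence: 8 steps (steps 1, 2, 4, 5, 6, 7, 8, 9).

Steps most likely to fail

Step 7. The nucleophilic primary radical may add too slowly to the electron-rich ring. Hydrogen abstraction from the medium, 1,6-hydrogen transfer from the OCH2O group or attack at the hindered ortho carbon could then compete. The fallback sets out from acid 11 and comes back at 14.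
- Electrophilic iodination (NIS, MeCN, 0 °C) should mark the most nucleophilic A-ring carbon, the future C4a, and give the iodo acid F1.
- DIC and N-hydroxyphthalimide convert it into the iodo redox-active ester F2.
- An intramolecular nickel-catalysed reductive decarboxylative cross-electrophile coupling (NiBr2·glyme, dtbbpy, Zn, DMA) then forms the same bond. The site is fixed by the iodine, because the radical is captured at aryl-nickel instead of adding to the arene.

Step 4. Protodeboronation of the hindered, electron-rich ortho-alkoxy boronic acid may outrun transmetalation. Facial discrimination may also be weak with the small methyl ester. The fallback sets out from 8 and 5 and comes back at 11.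
- The more active phosphine-free catalyst [Rh(OH)(cod)]2 (dioxane/H2O, rt) should give the racemic ester F3.
- A lipase (serine hydrolase class, chosen by screening, phosphate buffer/MTBE) then performs a kinetic resolution by hydrolysing the (S)-enantiomer to acid 11.
- The unreacted (R)-ester F4 is removed by extraction.

Step 9. Oxidative coupling of the phenoxyl radical or incomplete para-oxygenation may lower the return. Tautomerisation of the product towards a quinone methide in a drifting pH would erode configuration at C3. The fallback sets out from 15 and comes back at 16.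
- Azo coupling of the phenoxide with 4-sulfobenzenediazonium (aq. NaOH, 0 °C) can only occur at the free para carbon and gives the azo phenol F5.
- Sodium dithionite cleaves the azo bond to give the para-aminophenol F6.
- FeCl3 in dilute HCl oxidises this to the quinone imine, which hydrolyses to 16 under acidic conditions that do not enolise C3.

Further compounds
F1 | step 7 | (3S)-3-[3,4-dimethoxy-2-(methoxymethoxy)phenyl]-4-(2-iodo-4,5-dimethoxyphenoxy)butanoic acid | COCOc1c(ccc(OC)c1OC)[C@@H](COc2cc(OC)c(OC)cc2I)CC(=O)O
F2 | step 7 | 1,3-dioxoisoindolin-2-yl (3S)-3-[3,4-dimethoxy-2-(methoxymethoxy)phenyl]-4-(2-iodo-4,5-dimethoxyphenoxy)butanoate | COCOc1c(ccc(OC)c1OC)[C@@H](COc2cc(OC)c(OC)cc2I)CC(=O)ON3C(=O)c4ccccc4C3=O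
F3 | step 4 | racemic methyl 3-[3,4-dimethoxy-2-(methoxymethoxy)phenyl]-4-(3,4-dimethoxyphenoxy)butanoate | COCOc1c(ccc(OC)c1OC)C(COc2ccc(OC)c(OC)c2)CC(=O)OC
F4 | step 4 | methyl (3R)-3-[3,4-dimethoxy-2-(methoxymethoxy)phenyl]-4-(3,4-dimethoxyphenoxy)butanoate | COCOc1c(ccc(OC)c1OC)[C@H](COc2ccc(OC)c(OC)c2)CC(=O)OC
F5 | step 9 | 4-[(E)-{5-[(3S)-6,7-dimethoxy-3,4-dihydro-2H-chromen-3-yl]-4-hydroxy-2,3-dimethoxyphenyl}diazenyl]benzenesulfonic acid | Oc1c(cc(/N=N/c2ccc(cc2)S(=O)(=O)O)c(OC)c1OC)[C@H]3COc4cc(OC)c(OC)cc4C3
F6 | step 9 | 4-amino-6-[(3S)-6,7-dimethoxy-3,4-dihydro-2H-chromen-3-yl]-2,3-dimethoxyphenol | Oc1c(cc(N)c(OC)c1OC)[C@H]2COc3cc(OC)c(OC)cc3C2
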